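When you read these flasks at 5.0 min, the question is whether the left-handed product has stopped, and at what level.

in all of them: catalyst 1 mol%
- east: left-handed substrate 0.34 M; right-handed substrate 0.34 M; solid reagent 1 equiv; temperature 68 °C; run made earlier
- south-west: left-handed substrate 0.53 M; right-handed substrate 0.53 M; solid reagent 1 equiv; temperature 84 °C; run made earlier
- winter: left-handed substrate 0.24 M; right-handed substrate 0.24 M; solid reagent 1.00 equiv; temperature 75 °C; time 5.0 min
- autumn: left-handed substrate 0.24 M; right-handed substrate 0.24 M; solid reagent 1.00 equiv; temperature 90 °C; time 5.0 min
- dusk: left-handed substrate 0.24 M; right-handed substrate 0.24 M; solid reagent 1.00 equiv; temperature 60 °C; time 5.0 min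

east run (percent of the left-handed substrate and right-handed substrate together charged)

| time / min | left-handed product / % | left-handed substrate / % |
|---|---|---|
| 0.500 | 15.1 | 34.0 |
| 1.00 | 29.0 | 23.1 |
| 1.50 | 30.3 | 20.5 |
| 2.00 | 30.0 | 18.8 |
| 2.50 | 29.5 | 20.8 |
| 3.00 | 29.7 | 20.2 |

south-west run (percent of the left-handed substrate and right-handed substrate together charged)

| time / s | left-handed product / % | left-handed substrate / % |
|---|---|---|
| 10.0 | 5.1 | 45.6 |
| 25.0 | 11.5 | 39.1 |
| 40.0 | 19.3 | 29.7 |
| 60.0 | 30.1 | 21.2 |
| 90.0 | 31.2 | 18.8 |
| 120 | 30.8 | 19.1 |

(each reading ± 1 percentage point)

- which flask leads in amount of left-handed product, in percent of the left-handed substrate and right-handed substrate together charged ("all alike" within 1.5 percentage points) (winter / autumn / dusk / all alike)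
- how much left-handed product is there at the end, in percent of the left-handed substrate and right-handed substrate together charged: winter
- how much left-handed product is there at the end, in percent of the left-handed substrate and right-handed substrate together charged: autumn
- how much left-handed product is there at the end, in percent of the left-handed substrate and right-handed substrate together charged: dusk

- catalyst is single-handed; left-handed substrate and right-handed substrate are mirror images of each other, charged as a racemate, each of them at the stated concentration
- as a solid, counted per litre of solution: solid reagent
- at the start none of the solid reagent is in solution

I start with a bracket. From above, left-handed product cannot pass 50.0%, which is the left-handed substrate charged and, at 1.00 equiv, the solid reagent too. From below, an even split of the solid reagent between the mirror images gives 25.0%, and the last readings of both runs stand higher than that.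

To tighten it, look at where the runs stop. The left-handed product of the east run reads level from 1.50 min, and its last reading of left-handed substrate is 20.2%, so I take the solid reagent as the limiting reagent. The last readings of left-handed product, 29.7% and 30.8%, each good to 1 percentage point, average 60.5% of the charge of solid reagent: read so, this is the part of the charged solid reagent that ends as left-handed product, the reagent share. My bracket is therefore those two readings, an estimate and not a strict bound, with 30.2% for each flask. Its width of 1.1 points is smaller than the margin, so I expect all alike. The weak point is dusk, at 60 °C, colder than the east run at 68 °C, though the 5.0 min allowed is 3.33 times the east run's 1.50 min. Autumn, at 90 °C, also lies outside the range of the runs.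

The forecast, which sees “a modest kinetic resolution”, gives 30.3% for winter, 30.5% for autumn, 30% for dusk, and all alike, each figure inside my bracket.

The flasks give all alike: winter 30.3%, autumn 30.8%, dusk 29.8%.

    coupling partner + catalyst + left-handed substrate → catalyst + left-handed product (k = 72.0 M⁻² s⁻¹, Ea = 44.0 kJ mol⁻¹)
    coupling partner + catalyst + right-handed substrate → catalyst + right-handed product (k = 41.0 M⁻² s⁻¹, Ea = 40.0 kJ mol⁻¹)
    solid reagent ⇌ coupling partner, rate k3*(cs3 - [coupling partner]) while solid is left; crystals form when [coupling partner] > cs3 (solubility = 0.100 M, k = 0.0980 s⁻¹)
    (constants at 60 °C)

In autumn at 0.274 min, coupling partner goes to the left-handed substrate 1.7 times as fast as to the right-handed substrate, a share of 63.0% at that moment. The autumn end, with solid reagent at 0% of its charge, has 61.6% of the charged solid reagent as left-handed product, against the carried reagent share of 60.5%. Carried to a flask like autumn with 1.70 equiv of solid reagent, the reagent share reckons 51.4%, more than the cap, but this flask gives 47.0%, a share of 55.3%, with left-handed substrate down to 2.98%.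

(Readings and results were generated by integration with constants of no real substance; noise was put on by code.)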